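**Retrosynthetic overview**
1. Endgame: the hydroquinone comes from its dimethyl ether (oxidative demethylation, then reduction), the C3 acid from a C10 allyl group, and the C4=C5 isopropylidene from a C5 ketone by mixed titanium carbonyl coupling with acetone.
2. Ring A (C5–C10) is closed last, by aldol condensation of a C7 aldehyde with a C5 methyl ketone. Both arms come from a trans vinyl (C8)/methallyl (C9) pair put onto a ring C enone (C11=O, C9=C8) by conjugate addition–alkylation; the C10 chain enters by α'-allylation and is equilibrated to equatorial.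
3. The C11 enone comes from the C8 ketone by α'-methylation, enol triflate reduction and allylic oxidation (net 1,3-carbonyl transposition); the C11 oxygen is removed later by Wolff–Kishner reduction.
4. The strategy rests on ring C carrying the adjacent stereocentres C13 (H, CH3) and quaternary C14 (CH3, CH2Ar) with trans methyl groups. Both are set in one operation by copper-catalysed asymmetric addition of Me3Al to C13 of 2-(arylmethyl)cyclohex-2-enone and methylation of the C14 enolate anti to the new methyl.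
5. That enone is made from cyclohexane-1,3-dione (which becomes ring C) and 2,5-dimethoxy-3-methylbenzaldehyde by reductive alkylation and vinylogous-ester reduction/transposition.

Key step: step 6

Labels: Ar = 2,5-dimethoxy-3-methylphenyl. Carbons are labelled as in the target: ring C = C8, C9, C11, C12, C13, C14; ring A = C5, C6, C7, C8, C9, C10; C4 = isopropylidene carbon; C1–C3 = propanoic acid chain.
Assumption: the (S)-binaphthol/bis[(R)-1-phenylethyl]amine phosphoramidite is taken to deliver methyl to the enone face that gives (13S), by analogy with its sense on cyclohex-2-enone; if a test run shows the opposite sense, the mirror-image ligand is used and nothing else changes.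

**Route**

Step 1
Reactants: 1 4-methoxy-2-methylphenol; 2 formaldehyde (used as paraformaldehyde)
Product: 3 2-hydroxy-5-methoxy-3-methylbenzaldehyde
Conditions: MgCl2, Et3N, (CH2O)n, MeCN, reflux; 1 M HCl work-up
Reagents that add atoms: formaldehyde (from paraformaldehyde), C=O
Why: Magnesium phenoxide-directed ortho-formylation (Casnati–Skattebøl type) can only occur at the single free position ortho to the hydroxyl, the hydroxymethyl intermediate being oxidised by a second formaldehyde.

Step 2
Reactants: 3 2-hydroxy-5-methoxy-3-methylbenzaldehyde; 4 iodomethane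
Product: 5 2,5-dimethoxy-3-methylbenzaldehyde
Conditions: MeI, K2CO3, DMF, rt
Reagents that add atoms: iodomethane, CI
Why: Williamson O-methylation of the phenoxide is straightforward and gives the methyl ethers that survive every later step until the final oxidative unmasking.

Step 3
Reactants: 5 2,5-dimethoxy-3-methylbenzaldehyde; 6 cyclohexane-1,3-dione; 7 diethyl 2,6-dimethyl-1,4-dihydropyridine-3,5-dicarboxylate (Hantzsch ester)
Product: 9 2-(ArCH2)cyclohexane-1,3-dione, via Knoevenagel adduct 8 (not isolated)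
Conditions: L-proline (20 mol%), CH2Cl2, rt
Reagents that add atoms: cyclohexane-1,3-dione, O=C1CCCC(=O)C1
Why: Proline-catalysed Knoevenagel condensation gives the arylidene dione, whose strongly electrophilic alkene takes up hydride from the dihydropyridine (three-component reductive alkylation), so clean mono-C-alkylation results without O-alkylation or bis-adduct.

Step 4
Reactants: 9 2-(ArCH2)cyclohexane-1,3-dione; 10 2-methylpropan-1-ol
Product: 11 2-(ArCH2)-3-(2-methylpropoxy)cyclohex-2-en-1-one
Conditions: i-BuOH, TsOH·H2O (cat.), toluene, reflux, water separator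
Reagents that add atoms: 2-methylpropan-1-ol, CC(C)CO
Why: Acid-catalysed enol etherification of the symmetrical 2-substituted dione with azeotropic removal of water gives a single vinylogous ester.

Step 5
Reactants: 11 2-(ArCH2)-3-(2-methylpropoxy)cyclohex-2-en-1-one
Product: 13 2-(ArCH2)cyclohex-2-en-1-one, via allylic alcohol 12 (not isolated)
Conditions: LiAlH4, Et2O, 0 °C; then 1 M HCl, rt
Reagents that add atoms: none
Why: 1,2-Hydride reduction of the vinylogous ester carbonyl, then acid hydrolysis of the enol ether and β-elimination of water (Stork–Danheiser transposition), delivers the 2-substituted cyclohex-2-enone.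

Step 6
Reactants: 13 2-(ArCH2)cyclohex-2-en-1-one; 14 trimethylaluminium; 4 iodomethane
Product: 17 (2S,3S)-2-(ArCH2)-2,3-dimethylcyclohexan-1-one, via dimethylaluminium enolate 15 (not isolated), via lithium aluminate enolate 16 (not isolated)
Conditions: copper thiophene-2-carboxylate Cu(O2CC4H3S) (5 mol%), (S)-binaphthol/bis[(R)-1-phenylethyl]amine phosphoramidite (10 mol%), Me3Al, Et2O, −30 °C; then MeLi, THF, −30 °C; then MeI, HMPA, −30 → 0 °C; 1 M HCl work-up
Reagents that add atoms: trimethylaluminium, C[Al](C)C; iodomethane, CI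
Why: Transmetalation of Me3Al to the phosphoramidite-bound copper catalyst gives a chiral methylcopper species that π-complexes the enone, adds oxidatively at C13 and reductively eliminates, so the C13–CH3 bond forms on the enone face chosen by the ligand and a dimethylaluminium enolate 15 is left with its double bond fixed between C8 and C14. MeLi turns this weakly nucleophilic enolate into the lithium aluminate 16, which is C-methylated at C14 by MeI in THF/HMPA before it can equilibrate. The closest known reaction type is the Cu/phosphoramidite-catalysed conjugate addition of trialkylaluminium reagents to 2-substituted cyclohex-2-enones with alkylation of the resulting aluminium enolate; no ring is closed, and two C–C bonds and two stereocentres are made. C13 is controlled by the chiral catalyst (enantiofacial selectivity); C14 is controlled by the substrate, because allylic 1,2-strain with the in-plane arylmethyl group holds the C13 methyl pseudo-axial, so MeI attacks the opposite face and the two methyl groups end up trans (arylmethyl cis to the C13 methyl). The step needs 1,4- over 1,2-addition (secured by copper), an enolate at C14 only (it is generated by the addition itself) and C- over O-alkylation (soft iodide electrophile).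

Step 7
Reactants: 17 (2S,3S)-2-(ArCH2)-2,3-dimethylcyclohexan-1-one; 4 iodomethane
Product: 19 (2S,3S,6RS)-2-(ArCH2)-2,3,6-trimethylcyclohexan-1-one, via lithium enolate 18 (not isolated)
Conditions: LiN(i-Pr)2, THF, −78 °C; MeI, −78 → 0 °C
Reagents that add atoms: iodomethane, CI
Why: C14 is quaternary, so deprotonation can only occur at C9 and kinetic enolate methylation gives the α'-methyl ketone; the new C9 centre forms as an epimer mixture that is erased in step 8.

Step 8
Reactants: 19 (2S,3S,6RS)-2-(ArCH2)-2,3,6-trimethylcyclohexan-1-one; 20 N-phenylbis(trifluoromethanesulfonimide)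
Product: 22 (5S,6S)-6-(ArCH2)-2,5,6-trimethylcyclohex-1-en-1-yl trifluoromethanesulfonate, via potassium enolate 21 (not isolated)
Conditions: KN(SiMe3)2, THF, −78 → 0 °C; PhNTf2, 0 °C → rt
Reagents that add atoms: N-phenylbis(trifluoromethanesulfonimide), O=S(=O)(N(c1ccccc1)S(=O)(=O)C(F)(F)F)C(F)(F)F
Why: The only enolisable hydrogen sits on C9, so the tetrasubstituted C8=C9 enolate forms regiospecifically and is O-sulfonylated, as is routine for 2,2,6-trisubstituted cyclohexanones.

Step 9
Reactants: 22 (5S,6S)-6-(ArCH2)-2,5,6-trimethylcyclohex-1-en-1-yl trifluoromethanesulfonate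
Product: 23 (3S,4S)-3-(ArCH2)-1,3,4-trimethylcyclohex-1-ene
Conditions: Pd(OAc)2 (5 mol%), PPh3 (10 mol%), HCO2H, n-Bu3N, DMF, 60 °C
Reagents that add atoms: none
Why: Oxidative addition of zerovalent palladium into the vinyl C–O bond, formate exchange, decarboxylation and C–H reductive elimination replace the triflate by hydrogen without moving the C8=C9 double bond or touching the stereocentres.

Step 10
Reactants: 23 (3S,4S)-3-(ArCH2)-1,3,4-trimethylcyclohex-1-ene; 24 tert-butyl hydroperoxide
Product: 25 (4S,5S)-4-(ArCH2)-2,4,5-trimethylcyclohex-2-en-1-one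
Conditions: Rh2(cap)4 (dirhodium tetracaprolactamate, 1 mol%), t-BuOOH (70% aq.), K2CO3, CH2Cl2, rt
Reagents that add atoms: tert-butyl hydroperoxide, CC(C)(C)OO
Why: Radical allylic oxidation (hydrogen abstraction by tert-butylperoxyl, mixed peroxide, collapse to the enone) can only use C11H2, the single allylic ring methylene because C14 is quaternary, which places the carbonyl at C11 with the C9=C8 double bond and so completes the 1,3-transposition; the neopentyl benzylic CH2 should react more slowly.

Step 11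
Reactants: 25 (4S,5S)-4-(ArCH2)-2,4,5-trimethylcyclohex-2-en-1-one; 26 vinylmagnesium bromide; 27 chlorotrimethylsilane
Product: 28 {[(3R,4S,5S)-4-(ArCH2)-3-ethenyl-2,4,5-trimethylcyclohex-1-en-1-yl]oxy}trimethylsilane
Conditions: CH2=CHMgBr, CuBr·SMe2 (10 mol%), Me3SiCl, HMPA, THF, −78 °C; Et3N, pentane work-up
Reagents that add atoms: vinylmagnesium bromide, C=C[Mg]Br; chlorotrimethylsilane, C[Si](C)(C)Cl
Why: Chlorosilane-accelerated copper-catalysed conjugate addition puts vinyl on C8 by axial attack on the half-chair that keeps the C13 methyl equatorial, that is anti to both the pseudo-axial C14 arylmethyl group and the C13 methyl, which sets C8 and traps the C11–C9 enolate regiospecifically as its silyl ether.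

Step 12
Reactants: 28 {[(3R,4S,5S)-4-(ArCH2)-3-ethenyl-2,4,5-trimethylcyclohex-1-en-1-yl]oxy}trimethylsilane; 29 3-bromo-2-methylprop-1-ene
Product: 31 (2S,3R,4S,5S)-4-(ArCH2)-3-ethenyl-2,4,5-trimethyl-2-(2-methylprop-2-en-1-yl)cyclohexan-1-one, via lithium enolate 30 (not isolated)
Conditions: MeLi, THF, 0 °C → rt; then HMPA, CH2=C(CH3)CH2Br, −78 → 0 °C
Reagents that add atoms: 3-bromo-2-methylprop-1-ene, C=C(C)CBr
Why: MeLi cleaves the Si–O bond to the regiodefined lithium enolate, which is C-alkylated by the reactive allylic bromide on the face opposite the adjacent C8 vinyl group (the usual 2,3-trans outcome of conjugate addition–alkylation), so quaternary C9 is set with its methyl cis and its C10 arm trans to C7.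

Step 13
Reactants: 31 (2S,3R,4S,5S)-4-(ArCH2)-3-ethenyl-2,4,5-trimethyl-2-(2-methylprop-2-en-1-yl)cyclohexan-1-one
Product: 33 (1S,2S,3S,4S)-3-(ArCH2)-2-ethenyl-1,3,4-trimethyl-1-(2-methylprop-2-en-1-yl)cyclohexane, via hydrazone 32 (not isolated)
Conditions: N2H4·H2O, KOH, diethylene glycol, 130 °C, then 200 °C with removal of water, under argon
Reagents that add atoms: none
Why: Wolff–Kishner reduction (Huang-Minlon procedure) removes the C11 carbonyl through its hydrazone with loss of N2, a reaction that tolerates one α-quaternary neighbour, while the isolated alkenes, the aryl ethers and the non-enolisable C8 and C9 centres are unaffected.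

Step 14
Reactants: 33 (1S,2S,3S,4S)-3-(ArCH2)-2-ethenyl-1,3,4-trimethyl-1-(2-methylprop-2-en-1-yl)cyclohexane; 34 sodium periodate
Product: 35 (1S,2S,3S,6S)-2-(ArCH2)-2,3,6-trimethyl-6-(2-oxopropyl)cyclohexane-1-carbaldehyde
Conditions: OsO4 (2 mol%), NaIO4, 2,6-lutidine, dioxane–H2O (3:1), rt
Reagents that add atoms: sodium periodate (oxygen delivered through catalytic OsO4), [Na+].[O-]I(=O)(=O)=O
Why: Lemieux–Johnson cleavage (catalytic dihydroxylation, periodate glycol cleavage) turns the vinyl group into the C7 aldehyde and the methallyl group into the C5 methyl ketone under buffered conditions that leave the electron-rich arene alone, which ozone might not.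

Step 15
Reactants: 35 (1S,2S,3S,6S)-2-(ArCH2)-2,3,6-trimethyl-6-(2-oxopropyl)cyclohexane-1-carbaldehyde
Product: 37 (4aS,5S,6S,8aS)-5-(ArCH2)-5,6,8a-trimethyl-4a,5,6,7,8,8a-hexahydronaphthalen-2(1H)-one, via aldol 36 (not isolated)
Conditions: KOH, MeOH, 0 °C → rt
Reagents that add atoms: none
Why: Intramolecular aldol condensation of the 1,5-keto aldehyde closes ring A through the only six-membered mode (the ketone methyl C6 onto C7; attack by C10 would give a cyclobutane) and dehydration gives the enone, the trans ring fusion being carried over from steps 11 and 12 because the C8 hydrogen lies between two quaternary carbons and enolises slowly.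

Step 16
Reactants: 37 (4aS,5S,6S,8aS)-5-(ArCH2)-5,6,8a-trimethyl-4a,5,6,7,8,8a-hexahydronaphthalen-2(1H)-one; 38 3-bromoprop-1-ene
Product: 40 (4aR,5S,6S,8aR)-5-(ArCH2)-5,6,8a-trimethyl-1-(prop-2-en-1-yl)-4a,5,6,7,8,8a-hexahydronaphthalen-2(1H)-one (C1 epimers), via lithium dienolate 39 (not isolated)
Conditions: LiN(i-Pr)2, THF, −78 °C; CH2=CHCH2Br, DMPU, −78 → −20 °C
Reagents that add atoms: 3-bromoprop-1-ene, C=CCBr
Why: Kinetic deprotonation of the enone at C10, its only α' position, gives the cross-conjugated dienolate, which is allylated at C10; attack anti to the axial C9 methyl is expected to favour the axial epimer, and this is corrected in step 17.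

Step 17
Reactants: 40 (4aR,5S,6S,8aR)-5-(ArCH2)-5,6,8a-trimethyl-1-(prop-2-en-1-yl)-4a,5,6,7,8,8a-hexahydronaphthalen-2(1H)-one (C1 epimers)
Product: 42 (1S,4aR,5S,6S,8aR)-5-(ArCH2)-5,6,8a-trimethyl-1-(prop-2-en-1-yl)octahydronaphthalen-2(1H)-one, via C10-epimeric ketone 41 (not isolated)
Conditions: [(Ph3P)CuH]6, wet benzene, rt; then NaOMe, MeOH, rt; the minor epimer is separated and re-equilibrated
Reagents that add atoms: none
Why: Copper hydride conjugate reduction saturates C6=C7 without touching the allyl group, and base equilibration of C10 (α to the C5 ketone) should favour the equatorial allyl group, cis to the C9 methyl and free of the three syn-axial contacts of the axial epimer, which is the configuration of the target.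

Step 18
Reactants: 42 (1S,4aR,5S,6S,8aR)-5-(ArCH2)-5,6,8a-trimethyl-1-(prop-2-en-1-yl)octahydronaphthalen-2(1H)-one; 43 acetone
Product: 44 (1S,4aR,5S,6S,8aR)-5-(ArCH2)-5,6,8a-trimethyl-2-(propan-2-ylidene)-1-(prop-2-en-1-yl)decahydronaphthalene
Conditions: TiCl3(DME)1.5, Zn(Cu), DME, reflux; slow addition of 42 and acetone (4 equiv)
Reagents that add atoms: acetone, CC(C)=O
Why: Titanium-induced mixed carbonyl coupling (McMurry) forms the tetrasubstituted C4=C5 bond exactly where the carbonyl was, the excess acetone homocoupling only to a volatile alkene and the terminal alkene and aryl ethers being inert to low-valent titanium.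

Step 19
Reactants: 44 (1S,4aR,5S,6S,8aR)-5-(ArCH2)-5,6,8a-trimethyl-2-(propan-2-ylidene)-1-(prop-2-en-1-yl)decahydronaphthalene; 45 hydrogen peroxide
Product: 47 3-[(1S,4aR,5S,6S,8aR)-5-(ArCH2)-5,6,8a-trimethyl-2-(propan-2-ylidene)decahydronaphthalen-1-yl]propan-1-ol, via alkylborane 46 (not isolated)
Conditions: 9-BBN, THF, 0 °C → rt; then NaOH, H2O2, 0 °C → rt
Reagents that add atoms: hydrogen peroxide, OO
Why: Anti-Markovnikov hydroboration by the bulky dialkylborane takes place only at the monosubstituted alkene (the tetrasubstituted isopropylidene is inert) and oxidation gives the primary alcohol.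

Step 20
Reactants: 47 3-[(1S,4aR,5S,6S,8aR)-5-(ArCH2)-5,6,8a-trimethyl-2-(propan-2-ylidene)decahydronaphthalen-1-yl]propan-1-ol; 48 water
Product: 50 3-[(1S,4aR,5S,6S,8aR)-5-(ArCH2)-5,6,8a-trimethyl-2-(propan-2-ylidene)decahydronaphthalen-1-yl]propanoic acid, via aldehyde 49 (not isolated)
Conditions: TEMPO (20 mol%), PhI(OAc)2, MeCN–H2O (1:1), rt
Reagents that add atoms: water, O
Why: Oxoammonium-mediated oxidation takes the primary alcohol to the aldehyde and its hydrate on to the acid under near-neutral conditions that spare the tetrasubstituted alkene and the dimethoxyarene.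

Step 21
Reactants: 50 3-[(1S,4aR,5S,6S,8aR)-5-(ArCH2)-5,6,8a-trimethyl-2-(propan-2-ylidene)decahydronaphthalen-1-yl]propanoic acid; 48 water
Product: 52 3-[(1S,4aR,5S,6S,8aR)-5-[(2,5-dihydroxy-3-methylphenyl)methyl]-5,6,8a-trimethyl-2-(propan-2-ylidene)decahydronaphthalen-1-yl]propanoic acid (CNP0286368.1), via quinone 51 (not isolated)
Conditions: (NH4)2Ce(NO3)6, MeCN–H2O, 0 °C; then aq. Na2S2O4, EtOAc, rt, under argon
Reagents that add atoms: water, O
Why: Single-electron oxidation of the 1,4-dimethoxyarene with capture of water gives the p-quinone and dithionite reduces it to the hydroquinone, which avoids Lewis-acidic ether cleavage that would endanger the isopropylidene group.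

**Compound list**
1 | 4-methoxy-2-methylphenol | Cc1cc(OC)ccc1O | starting material
2 | formaldehyde (as paraformaldehyde) | C=O | starting material
3 | 2-hydroxy-5-methoxy-3-methylbenzaldehyde | O=Cc1cc(OC)cc(C)c1O | intermediate
4 | iodomethane | CI | starting material
5 | 2,5-dimethoxy-3-methylbenzaldehyde | O=Cc1cc(OC)cc(C)c1OC | intermediate
6 | cyclohexane-1,3-dione | O=C1CCCC(=O)C1 | starting material
7 | diethyl 2,6-dimethyl-1,4-dihydropyridine-3,5-dicarboxylate (Hantzsch ester) | CCOC(=O)C1=C(C)NC(C)=C(C(=O)OCC)C1 | starting material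
8 | 2-[(2,5-dimethoxy-3-methylphenyl)methylidene]cyclohexane-1,3-dione | O=C1CCCC(=O)C1=Cc1cc(OC)cc(C)c1OC | intermediate
9 | 2-[(2,5-dimethoxy-3-methylphenyl)methyl]cyclohexane-1,3-dione | O=C1CCCC(=O)C1Cc1cc(OC)cc(C)c1OC | intermediate
10 | 2-methylpropan-1-ol | CC(C)CO | starting material
11 | 2-[(2,5-dimethoxy-3-methylphenyl)methyl]-3-(2-methylpropoxy)cyclohex-2-en-1-one | CC(C)COC1=C(Cc2cc(OC)cc(C)c2OC)C(=O)CCC1 | intermediate
12 | 2-[(2,5-dimethoxy-3-methylphenyl)methyl]-3-(2-methylpropoxy)cyclohex-2-en-1-ol | CC(C)COC1=C(Cc2cc(OC)cc(C)c2OC)C(O)CCC1 | intermediate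
13 | 2-[(2,5-dimethoxy-3-methylphenyl)methyl]cyclohex-2-en-1-one | O=C1CCCC=C1Cc1cc(OC)cc(C)c1OC | intermediate
14 | trimethylaluminium | C[Al](C)C | starting material
15 | dimethyl{[(3S)-2-[(2,5-dimethoxy-3-methylphenyl)methyl]-3-methylcyclohex-1-en-1-yl]oxy}alumane | C[Al](C)OC1=C(Cc2cc(OC)cc(C)c2OC)[C@@H](C)CCC1 | intermediate
16 | lithium trimethyl{[(3S)-2-[(2,5-dimethoxy-3-methylphenyl)methyl]-3-methylcyclohex-1-en-1-yl]oxy}aluminate | [Li+].C[Al-](C)(C)OC1=C(Cc2cc(OC)cc(C)c2OC)[C@@H](C)CCC1 | intermediate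
17 | (2S,3S)-2-[(2,5-dimethoxy-3-methylphenyl)methyl]-2,3-dimethylcyclohexan-1-one | O=C1CCC[C@H](C)[C@]1(C)Cc1cc(OC)cc(C)c1OC | intermediate
18 | lithium (5S,6S)-6-[(2,5-dimethoxy-3-methylphenyl)methyl]-5,6-dimethylcyclohex-1-en-1-olate | [Li]OC1=CCC[C@H](C)[C@]1(C)Cc1cc(OC)cc(C)c1OC | intermediate
19 | (2S,3S,6RS)-2-[(2,5-dimethoxy-3-methylphenyl)methyl]-2,3,6-trimethylcyclohexan-1-one | O=C1C(C)CC[C@H](C)[C@]1(C)Cc1cc(OC)cc(C)c1OC | intermediate
20 | N-phenylbis(trifluoromethanesulfonimide) | O=S(=O)(N(c1ccccc1)S(=O)(=O)C(F)(F)F)C(F)(F)F | starting material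
21 | potassium (5S,6S)-6-[(2,5-dimethoxy-3-methylphenyl)methyl]-2,5,6-trimethylcyclohex-1-en-1-olate | [K]OC1=C(C)CC[C@H](C)[C@]1(C)Cc1cc(OC)cc(C)c1OC | intermediate
22 | (5S,6S)-6-[(2,5-dimethoxy-3-methylphenyl)methyl]-2,5,6-trimethylcyclohex-1-en-1-yl trifluoromethanesulfonate | O=S(=O)(OC1=C(C)CC[C@H](C)[C@]1(C)Cc1cc(OC)cc(C)c1OC)C(F)(F)F | intermediate
23 | (3S,4S)-3-[(2,5-dimethoxy-3-methylphenyl)methyl]-1,3,4-trimethylcyclohex-1-ene | C1=C(C)CC[C@H](C)[C@]1(C)Cc1cc(OC)cc(C)c1OC | intermediate
24 | tert-butyl hydroperoxide | CC(C)(C)OO | starting material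
25 | (4S,5S)-4-[(2,5-dimethoxy-3-methylphenyl)methyl]-2,4,5-trimethylcyclohex-2-en-1-one | C1=C(C)C(=O)C[C@H](C)[C@]1(C)Cc1cc(OC)cc(C)c1OC | intermediate
26 | vinylmagnesium bromide | C=C[Mg]Br | starting material
27 | chlorotrimethylsilane | C[Si](C)(C)Cl | starting material
28 | {[(3R,4S,5S)-4-[(2,5-dimethoxy-3-methylphenyl)methyl]-3-ethenyl-2,4,5-trimethylcyclohex-1-en-1-yl]oxy}trimethylsilane | C=C[C@H]1C(C)=C(O[Si](C)(C)C)C[C@H](C)[C@]1(C)Cc1cc(OC)cc(C)c1OC | intermediate
29 | 3-bromo-2-methylprop-1-ene | C=C(C)CBr | starting material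
30 | lithium (3R,4S,5S)-4-[(2,5-dimethoxy-3-methylphenyl)methyl]-3-ethenyl-2,4,5-trimethylcyclohex-1-en-1-olate | C=C[C@H]1C(C)=C(O[Li])C[C@H](C)[C@]1(C)Cc1cc(OC)cc(C)c1OC | intermediate
31 | (2S,3R,4S,5S)-4-[(2,5-dimethoxy-3-methylphenyl)methyl]-3-ethenyl-2,4,5-trimethyl-2-(2-methylprop-2-en-1-yl)cyclohexan-1-one | C=C[C@H]1[C@@](C)(C(=O)C[C@H](C)[C@]1(C)Cc1cc(OC)cc(C)c1OC)CC(C)=C | intermediate
32 | hydrazone of ketone 31 | C=C[C@H]1[C@@](C)(C(=NN)C[C@H](C)[C@]1(C)Cc1cc(OC)cc(C)c1OC)CC(C)=C | intermediate
33 | (1S,2S,3S,4S)-3-[(2,5-dimethoxy-3-methylphenyl)methyl]-2-ethenyl-1,3,4-trimethyl-1-(2-methylprop-2-en-1-yl)cyclohexane | C=C[C@H]1[C@@](C)(CC[C@H](C)[C@]1(C)Cc1cc(OC)cc(C)c1OC)CC(C)=C | intermediate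
34 | sodium periodate | [Na+].[O-]I(=O)(=O)=O | starting material
35 | (1S,2S,3S,6S)-2-[(2,5-dimethoxy-3-methylphenyl)methyl]-2,3,6-trimethyl-6-(2-oxopropyl)cyclohexane-1-carbaldehyde | O=C[C@H]1[C@@](C)(CC[C@H](C)[C@]1(C)Cc1cc(OC)cc(C)c1OC)CC(C)=O | intermediate
36 | 5-[(2,5-dimethoxy-3-methylphenyl)methyl]-4-hydroxy-5,6,8a-trimethyloctahydronaphthalen-2(1H)-one (ring fusion as in 37, C4 carbinol epimers) | O=C1CC(O)[C@H]2[C@@](C)(CC[C@H](C)[C@]2(C)Cc3cc(OC)cc(C)c3OC)C1 | intermediate
37 | (4aS,5S,6S,8aS)-5-[(2,5-dimethoxy-3-methylphenyl)methyl]-5,6,8a-trimethyl-4a,5,6,7,8,8a-hexahydronaphthalen-2(1H)-one | O=C1C=C[C@H]2[C@@](C)(CC[C@H](C)[C@]2(C)Cc3cc(OC)cc(C)c3OC)C1 | intermediate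
38 | 3-bromoprop-1-ene | C=CCBr | starting material
39 | lithium dienolate of enone 37 (C5 oxygen, C10=C5 and C6=C7 double bonds) | [Li]OC1C=C[C@H]2[C@@](C)(CC[C@H](C)[C@]2(C)Cc3cc(OC)cc(C)c3OC)C=1 | intermediate
40 | (4aR,5S,6S,8aR)-5-[(2,5-dimethoxy-3-methylphenyl)methyl]-5,6,8a-trimethyl-1-(prop-2-en-1-yl)-4a,5,6,7,8,8a-hexahydronaphthalen-2(1H)-one, C1 epimers | O=C1C=C[C@H]2[C@@](C)(CC[C@H](C)[C@]2(C)Cc3cc(OC)cc(C)c3OC)C1CC=C | intermediate
41 | (4aR,5S,6S,8aR)-5-[(2,5-dimethoxy-3-methylphenyl)methyl]-5,6,8a-trimethyl-1-(prop-2-en-1-yl)octahydronaphthalen-2(1H)-one, C1 epimers | O=C1CC[C@H]2[C@@](C)(CC[C@H](C)[C@]2(C)Cc3cc(OC)cc(C)c3OC)C1CC=C | intermediate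
42 | (1S,4aR,5S,6S,8aR)-5-[(2,5-dimethoxy-3-methylphenyl)methyl]-5,6,8a-trimethyl-1-(prop-2-en-1-yl)octahydronaphthalen-2(1H)-one | O=C1CC[C@H]2[C@@](C)(CC[C@H](C)[C@]2(C)Cc3cc(OC)cc(C)c3OC)[C@@H]1CC=C | intermediate
43 | acetone | CC(C)=O | starting material
44 | (1S,4aR,5S,6S,8aR)-5-[(2,5-dimethoxy-3-methylphenyl)methyl]-5,6,8a-trimethyl-2-(propan-2-ylidene)-1-(prop-2-en-1-yl)decahydronaphthalene | CC(C)=C1CC[C@H]2[C@@](C)(CC[C@H](C)[C@]2(C)Cc3cc(OC)cc(C)c3OC)[C@@H]1CC=C | intermediate
45 | hydrogen peroxide | OO | starting material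
46 | 9-{3-[(1S,4aR,5S,6S,8aR)-5-[(2,5-dimethoxy-3-methylphenyl)methyl]-5,6,8a-trimethyl-2-(propan-2-ylidene)decahydronaphthalen-1-yl]propyl}-9-borabicyclo[3.3.1]nonane | CC(C)=C1CC[C@H]2[C@@](C)(CC[C@H](C)[C@]2(C)Cc3cc(OC)cc(C)c3OC)[C@@H]1CCCB4C5CCCC4CCC5 | intermediate
47 | 3-[(1S,4aR,5S,6S,8aR)-5-[(2,5-dimethoxy-3-methylphenyl)methyl]-5,6,8a-trimethyl-2-(propan-2-ylidene)decahydronaphthalen-1-yl]propan-1-ol | CC(C)=C1CC[C@H]2[C@@](C)(CC[C@H](C)[C@]2(C)Cc3cc(OC)cc(C)c3OC)[C@@H]1CCCO | intermediate
48 | water | O | starting material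
49 | 3-[(1S,4aR,5S,6S,8aR)-5-[(2,5-dimethoxy-3-methylphenyl)methyl]-5,6,8a-trimethyl-2-(propan-2-ylidene)decahydronaphthalen-1-yl]propanal | CC(C)=C1CC[C@H]2[C@@](C)(CC[C@H](C)[C@]2(C)Cc3cc(OC)cc(C)c3OC)[C@@H]1CCC=O | intermediate
50 | 3-[(1S,4aR,5S,6S,8aR)-5-[(2,5-dimethoxy-3-methylphenyl)methyl]-5,6,8a-trimethyl-2-(propan-2-ylidene)decahydronaphthalen-1-yl]propanoic acid | CC(C)=C1CC[C@H]2[C@@](C)(CC[C@H](C)[C@]2(C)Cc3cc(OC)cc(C)c3OC)[C@@H]1CCC(=O)O | intermediate
51 | 3-[(1S,4aR,5S,6S,8aR)-5,6,8a-trimethyl-5-[(5-methyl-3,6-dioxocyclohexa-1,4-dien-1-yl)methyl]-2-(propan-2-ylidene)decahydronaphthalen-1-yl]propanoic acid | CC(C)=C1CC[C@H]2[C@@](C)(CC[C@H](C)[C@]2(C)CC3=CC(=O)C=C(C)C3=O)[C@@H]1CCC(=O)O | intermediate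
52 | 3-[(1S,4aR,5S,6S,8aR)-5-[(2,5-dihydroxy-3-methylphenyl)methyl]-5,6,8a-trimethyl-2-(propan-2-ylidene)decahydronaphthalen-1-yl]propanoic acid (CNP0286368.1) | CC(C)=C1CC[C@H]2[C@@](C)(CC[C@H](C)[C@]2(C)Cc2cc(O)cc(C)c2O)[C@@H]1CCC(=O)O | target

**Totals**
Total step count: 21. Longest linear sequence: 21 steps (compound 1 to compound 52).

**Steps most likely to fail**

Step 6. The bulky 2-arylmethyl group may slow the copper-mediated addition, so that background or 1,2-addition erodes the enantiofacial selectivity, and the aluminate enolate may be protonated or O-methylated instead of C-methylated. The fallback sets out from aldehyde 5 and returns at ketone 17. Commercial cyclohex-2-enone is treated with Me2Zn under Cu(OTf)2/phosphoramidite catalysis (toluene, −30 °C), and the zinc enolate is trapped in the same flask with aldehyde 5 to give the trans aldol adduct F1. Mesylation (MeSO2Cl, Et3N, CH2Cl2) gives the mesylate F2, and elimination with DBU gives the (E)-arylidene ketone F3, in which C13 has been set by a very well-established enantioselective addition to the unsubstituted enone. Conjugate reduction with LiBH(s-Bu)3 (THF, −78 °C) regenerates the C8–C14 enolate, which is methylated with MeI anti to the C13 methyl to give 17.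

Step 12. C-alkylation of the tetrasubstituted enolate, which lies between two fully substituted carbons, may be slow, so that proton transfer, O-alkylation or attack on the face of the vinyl group compete. The fallback sets out from silyl enol ether 28 and returns at ketone 31. The lithium enolate generated with MeLi is O-acylated with 2-methylprop-2-en-1-yl chloroformate to the enol carbonate F4. Pd(PPh3)4 (THF, rt) then effects decarboxylative allylation (Tsuji reaction): the π-allylpalladium/enolate ion pair recombines at C9 under neutral conditions, on the face away from the vinyl group.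

Step 18. The hindered, α-branched C5 ketone may stop at the pinacol or be reduced instead of cross-coupling, and titanium enolates may epimerise C10. The fallback sets out from ketone 42 and returns at alkene 44. The lithium enolate of S-phenyl 2-methylpropanethioate (LiN(i-Pr)2, THF, −78 → 0 °C) adds to the C5 carbonyl and the aldolate closes, with loss of thiophenolate, to the spiro β-lactone F5. Heating (toluene, sealed tube, 150 °C) expels CO2 by [2+2] cycloreversion and leaves the C4=C5 isopropylidene exactly where the carbonyl was.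

Further compounds
F1 | step 6 | (3S)-2-[(2,5-dimethoxy-3-methylphenyl)(hydroxy)methyl]-3-methylcyclohexan-1-one, 2,3-trans, carbinol epimers | O=C1CCC[C@H](C)[C@H]1C(O)c1cc(OC)cc(C)c1OC
F2 | step 6 | methanesulfonate of F1 | O=C1CCC[C@H](C)[C@H]1C(OS(C)(=O)=O)c1cc(OC)cc(C)c1OC
F3 | step 6 | (2E,3S)-2-[(2,5-dimethoxy-3-methylphenyl)methylidene]-3-methylcyclohexan-1-one | O=C1CCC[C@H](C)/C1=C\c2cc(OC)cc(C)c2OC
F4 | step 12 | (3R,4S,5S)-4-[(2,5-dimethoxy-3-methylphenyl)methyl]-3-ethenyl-2,4,5-trimethylcyclohex-1-en-1-yl 2-methylprop-2-en-1-yl carbonate | C=C[C@H]1C(C)=C(OC(=O)OCC(C)=C)C[C@H](C)[C@]1(C)Cc1cc(OC)cc(C)c1OC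
F5 | step 18 | spiro β-lactone of ketone 42 (3,3-dimethyloxetan-2-one spiro-fused at C5, C5 epimers) | CC1(C)C(=O)OC12CC[C@H]3[C@@](C)(CC[C@H](C)[C@]3(C)Cc4cc(OC)cc(C)c4OC)[C@@H]2CC=C
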